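**Retrosynthetic overview**
1. The 14-OH and the 12E alkene come from a (13Z)-anti-β-hydroxyallylsilane, by OH-directed epoxidation and anti-Peterson opening (1,3-transposition).
2. Key disconnection, C13–C14 and C11–C12 in one flask. C14 is used as an α-oxygenated carbanion (d1), the sparteine-lithiated carbamate of (3Z,6Z)-nonadienol. It bonds to C13 of (E)-Me3SiCH=CH-9-BBN; both carbons are natural acceptor sites of the 1,4-dioxygenated C11–C14 unit. The chiral γ-silylallylborane that results (a β-anion equivalent of an allylic alcohol) then adds to the cyclopropyl aldehyde.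
3. The aldehyde comes from a dimethylamide. The eight-membered lactone is the second ring formed, by ring-closing metathesis.
4. The cyclopropane is the first ring formed, by 3-exo-tet attack of amide enolate C10 on epoxide carbon C8 (an a2 partner; two α-carbons are joined). One Shi epoxidation is thereby relayed into C7, C8 and C10.
5. The epoxy amide comes from the Eschenmoser–Claisen product of hexa-1,5-dien-3-ol.

Assumption: the SMILES is read as 7R,8R,10R,11S,14S with 4Z,12E,16Z,19Z (C1 = lactone carbonyl, C22 = chain end; this numbering is used throughout). (+)-Sparteine, the D-fructose-derived Shi ketone and (3Z,6Z)-nona-3,6-dien-1-ol are taken as catalogue items.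

**Route**

Step 1
Reactants: 1 hexa-1,5-dien-3-ol (racemic); 2 N,N-dimethylacetamide dimethyl acetal
Product: 4 (4E)-N,N-dimethylocta-4,7-dienamide, via ketene N,O-acetal 3 (not isolated)
Conditions: 2 (1.5 equiv), xylenes, 140 °C, MeOH distilled off, 6 h
Reagents that add atoms: 2 N,N-dimethylacetamide dimethyl acetal, CC(OC)(OC)N(C)C
Why: Eschenmoser–Claisen rearrangement: exchange of one OMe for the allylic alkoxide and loss of MeOH give 3, whose chair [3,3] shift with the allyl substituent equatorial delivers the E-C7=C8 alkene and destroys the carbinol centre, so racemic 1 suffices and the terminal alkene is untouched.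

Step 2
Reactants: 4 (4E)-N,N-dimethylocta-4,7-dienamide
Product: 5 3-[(2R,3R)-3-(prop-2-en-1-yl)oxiran-2-yl]-N,N-dimethylpropanamide
Conditions: D-fructose-derived Shi ketone (30 mol%), KHSO5 (as Oxone, 2KHSO5·KHSO4·K2SO4, 1.4 equiv), K2CO3, Bu4NHSO4 (4 mol%), MeCN–CH2(OMe)2/aq Na2B4O7–Na2EDTA buffer (pH 10.5), 0 °C, 3 h
Reagents that add atoms: potassium peroxymonosulfate, [K+].[O-]S(=O)(=O)OO
Why: Shi asymmetric epoxidation: the fructose-derived dioxirane attacks E-1,2-dialkyl alkenes through a spiro transition state to give the R,R-epoxide (about 90–95% ee expected) and reacts far more slowly with the monosubstituted alkene, so C7 (final) and C8 (to be inverted) are set here.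

Step 3
Reactants: 5 3-[(2R,3R)-3-(prop-2-en-1-yl)oxiran-2-yl]-N,N-dimethylpropanamide; 6 pent-4-enoyl chloride
Product: 9 (1R)-1-[(1R,2R)-2-(dimethylcarbamoyl)cyclopropyl]but-3-en-1-yl pent-4-enoate, via lithium enolate 7 (not isolated), via lithium alkoxide 8 (not isolated)
Conditions: LiN(iPr)2 (1.05 equiv), THF, −78 → 0 °C, 2 h; then 6 (2.2 equiv), −78 → 0 °C
Reagents that add atoms: 6 pent-4-enoyl chloride, C=CCCC(=O)Cl
Why: Intramolecular enolate–epoxide alkylation (3-exo-tet, a d2 + a2 union that makes the C8–C10 bond between two α-carbons) followed by O-acylation: the amide enolate opens the nearer epoxide carbon C8 from the back (inversion, 8R) while the C7–O bond is untouched (7R), the carboxamide takes the trans position away from the carbinol chain (10R), and the alkoxide 8 is acylated in the same flask.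

Step 4
Reactants: 9 (1R)-1-[(1R,2R)-2-(dimethylcarbamoyl)cyclopropyl]but-3-en-1-yl pent-4-enoate
Product: 10 (1R,2R)-N,N-dimethyl-2-[(2R,4Z)-8-oxo-3,6,7,8-tetrahydro-2H-oxocin-2-yl]cyclopropane-1-carboxamide
Conditions: RuCl2(=CHPh)(PCy3)(SIMes) (second-generation Grubbs catalyst, 5 mol%), 1,4-benzoquinone (10 mol%), CH2Cl2 (2 mM), reflux, 12 h
Reagents that add atoms: none
Why: Ring-closing metathesis: only the two terminal alkenes are present, loss of ethene drives closure, the eight-membered ring can hold only the Z-C4=C5 alkene, and high dilution holds back oligomers.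

Step 5
Reactants: 10 (1R,2R)-N,N-dimethyl-2-[(2R,4Z)-8-oxo-3,6,7,8-tetrahydro-2H-oxocin-2-yl]cyclopropane-1-carboxamide
Product: 12 (1R,2R)-2-[(2R,4Z)-8-oxo-3,6,7,8-tetrahydro-2H-oxocin-2-yl]cyclopropane-1-carbaldehyde, via zirconium hemiaminal 11 (not isolated)
Conditions: Cp2Zr(H)Cl (1.6 equiv), THF, 23 °C, 20 min; H2O/SiO2 work-up
Reagents that add atoms: water, O
Why: Schwartz-reagent reduction of a tertiary amide: Zr–H adds once to the amide carbonyl to give the stable hemiaminal 11, which collapses to the aldehyde only on aqueous work-up, and this addition is much faster than attack on the lactone or the internal Z alkene, while no stereocentre is touched and the trans aldehyde is the stable epimer.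

Step 6
Reactants: 13 (3Z,6Z)-nona-3,6-dien-1-ol; 14 N,N-diisopropylcarbamoyl chloride
Product: 15 (3Z,6Z)-nona-3,6-dien-1-yl N,N-diisopropylcarbamate
Conditions: 14 (1.2 equiv), Et3N (1.5 equiv), CH2Cl2, reflux, 24 h
Reagents that add atoms: 14 N,N-diisopropylcarbamoyl chloride, CC(C)N(C(C)C)C(=O)Cl
Why: Carbamoylation of a primary alcohol (acyl substitution) installs the group that later directs lithiation and then leaves, without touching the Z,Z-diene.

Step 7
Reactants: 16 ethynyltrimethylsilane; 17 9-borabicyclo[3.3.1]nonane (9-BBN-H)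
Product: 18 B-[(E)-2-(trimethylsilyl)ethenyl]-9-BBN
Conditions: 17 (0.5 M in THF, 1.0 equiv), 16 (2.0 equiv), 0 → 23 °C, 3 h; volatiles removed, redissolved in Et2O under Ar
Reagents that add atoms: 17 9-BBN-H, B1C2CCCC1CCC2
Why: Alkyne hydroboration: syn addition of B–H with boron on the unhindered terminal carbon gives the E-alkenylborane, and excess alkyne suppresses double hydroboration.

Step 8 (key step)
Reactants: 15 (3Z,6Z)-nona-3,6-dien-1-yl N,N-diisopropylcarbamate; 18 B-[(E)-2-(trimethylsilyl)ethenyl]-9-BBN; 12 (1R,2R)-2-[(2R,4Z)-8-oxo-3,6,7,8-tetrahydro-2H-oxocin-2-yl]cyclopropane-1-carbaldehyde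
Product: 23 (8R,5Z)-8-{(1R,2S)-free descriptor form: (1R,2R)-2-[(1R,2S,3Z,6Z,9Z)-1-hydroxy-2-(trimethylsilyl)dodeca-3,6,9-trien-1-yl]cyclopropyl}-3,4,7,8-tetrahydro-2H-oxocin-2-one, via lithiated carbamate 19 (not isolated), via borate complex 20 (not isolated), via allylborane 21 (not isolated), via borinic ester 22 (not isolated)
Conditions: 15 (1.3 equiv), (+)-sparteine (1.3 equiv), s-BuLi (1.25 equiv), Et2O, −78 °C, 5 h; 18 (1.4 equiv), −78 °C 30 min, −40 °C 1 h; recool to −78 °C, 12 (1.0 equiv), → 23 °C; HOCH2CH2NH2 work-up; chromatography removes minor diastereomers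
Reagents that add atoms: 18 B-[(E)-2-(trimethylsilyl)ethenyl]-9-BBN, C[Si](C)(C)/C=C/B1C2CCCC1CCC2; 12 cyclopropyl aldehyde, O=C[C@@H]1C[C@H]1[C@H]1C/C=C\CCC(=O)O1
Why: Hoppe asymmetric lithiation, Matteson-type 1,2-metallate rearrangement and Zimmerman–Traxler allylboration in one flask: s-BuLi/(+)-sparteine removes the pro-R hydrogen next to the carbamate oxygen to give the configurationally stable C14 carbanion 19 (a carbinol carbon acting as nucleophile), boron captures it with retention (20), the silylvinyl group shifts to C14 anti to the leaving carbamate with inversion (C13–C14 bond, 21), and 21 adds to the aldehyde of 12, not to the lactone, through a chair with the C15 chain axial away from the 9-BBN cage and the E-silyl group equatorial, which gives the 13Z alkene, the anti C11/C12 pair and the carbinol configuration of the target under reagent control.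

Step 9
Reactants: 23 (13Z)-anti-β-hydroxyallylsilane
Product: 25 (8R,5Z)-8-{(1R,2R)-2-[(1S,2E,4S,6Z,9Z)-1,4-dihydroxydodeca-2,6,9-trien-1-yl]cyclopropyl}-3,4,7,8-tetrahydro-2H-oxocin-2-one, via epoxysilane 24 (not isolated)
Conditions: VO(acac)2 (5 mol%), t-BuOOH (1.1 equiv, decane), CH2Cl2, 0 °C, 2 h; aq Na2S2O3; crude 24 in THF–H2O–AcOH (8:1:1), 0 °C, 30 min
Reagents that add atoms: tert-butyl hydroperoxide, CC(C)(C)OO
Why: Hydroxyl-directed vanadium epoxidation followed by Peterson-type anti elimination (net anti SE2′ oxygenation of an allylsilane): with H12 eclipsing the Z alkene (A1,3 strain) the C11 vanadate reaches only the homoallylic C13=C14 bond and only its face opposite silicon, so the three remote Z alkenes are left alone, and anti-periplanar loss of Me3Si and the C13–O bond gives the 12E alkene and the 14S alcohol.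

**Compound list**
1 | hexa-1,5-dien-3-ol (racemic) | C=CCC(O)C=C | starting material
2 | N,N-dimethylacetamide dimethyl acetal | CC(OC)(OC)N(C)C | starting material
3 | 1-(hexa-1,5-dien-3-yloxy)-N,N-dimethylethenamine, ketene N,O-acetal (not isolated) | C=C(N(C)C)OC(C=C)CC=C | intermediate
4 | (4E)-N,N-dimethylocta-4,7-dienamide | CN(C)C(=O)CC/C=C/CC=C | intermediate
5 | 3-[(2R,3R)-3-(prop-2-en-1-yl)oxiran-2-yl]-N,N-dimethylpropanamide | CN(C)C(=O)CC[C@H]1O[C@@H]1CC=C | intermediate
6 | pent-4-enoyl chloride | C=CCCC(=O)Cl | starting material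
7 | lithium (Z)-enolate of 5 (not isolated) | CN(C)/C(O[Li])=C/C[C@H]1O[C@@H]1CC=C | intermediate
8 | lithium (1R)-1-[(1R,2R)-2-(dimethylcarbamoyl)cyclopropyl]but-3-en-1-olate (not isolated) | CN(C)C(=O)[C@@H]1C[C@H]1[C@H](O[Li])CC=C | intermediate
9 | (1R)-1-[(1R,2R)-2-(dimethylcarbamoyl)cyclopropyl]but-3-en-1-yl pent-4-enoate | CN(C)C(=O)[C@@H]1C[C@H]1[C@H](OC(=O)CCC=C)CC=C | intermediate
10 | (1R,2R)-N,N-dimethyl-2-[(2R,4Z)-8-oxo-3,6,7,8-tetrahydro-2H-oxocin-2-yl]cyclopropane-1-carboxamide | CN(C)C(=O)[C@@H]1C[C@H]1[C@H]1C/C=C\CCC(=O)O1 | intermediate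
11 | O-(chlorozirconocenyl) hemiaminal of 10, Cp rings drawn σ-bound, C11 unassigned (not isolated) | CN(C)C(O[Zr](Cl)(C1C=CC=C1)C1C=CC=C1)[C@@H]1C[C@H]1[C@H]1C/C=C\CCC(=O)O1 | intermediate
12 | (1R,2R)-2-[(2R,4Z)-8-oxo-3,6,7,8-tetrahydro-2H-oxocin-2-yl]cyclopropane-1-carbaldehyde | O=C[C@@H]1C[C@H]1[C@H]1C/C=C\CCC(=O)O1 | intermediate
13 | (3Z,6Z)-nona-3,6-dien-1-ol | CC/C=C\C/C=C\CCO | starting material
14 | N,N-diisopropylcarbamoyl chloride | CC(C)N(C(C)C)C(=O)Cl | starting material
15 | (3Z,6Z)-nona-3,6-dien-1-yl N,N-diisopropylcarbamate | CC/C=C\C/C=C\CCOC(=O)N(C(C)C)C(C)C | intermediate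
16 | ethynyltrimethylsilane | C#C[Si](C)(C)C | starting material
17 | 9-borabicyclo[3.3.1]nonane (9-BBN-H, sold as dimer or THF solution) | B1C2CCCC1CCC2 | starting material
18 | B-[(E)-2-(trimethylsilyl)ethenyl]-9-BBN | C[Si](C)(C)/C=C/B1C2CCCC1CCC2 | intermediate
19 | (1R,3Z,6Z)-1-lithionona-3,6-dien-1-yl N,N-diisopropylcarbamate, (+)-sparteine complex, ligand omitted (not isolated) | CC/C=C\C/C=C\C[C@@H]([Li])OC(=O)N(C(C)C)C(C)C | intermediate
20 | lithium borate from 19 and 18, C14 R (not isolated) | CC/C=C\C/C=C\C[C@@H]([B-]1(/C=C/[Si](C)(C)C)C2CCCC1CCC2)OC(=O)N(C(C)C)C(C)C.[Li+] | intermediate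
21 | B-[(1E,3S,5Z,8Z)-1-(trimethylsilyl)undeca-1,5,8-trien-3-yl]-9-BBN (not isolated) | CC/C=C\C/C=C\C[C@H](B1C2CCCC1CCC2)/C=C/[Si](C)(C)C | intermediate
22 | 9-BBN borinic ester (C11–O–B) of 23 (not isolated) | CC/C=C\C/C=C\C/C=C\[C@H]([Si](C)(C)C)[C@H](OB2C3CCCC2CCC3)[C@@H]1C[C@H]1[C@H]1C/C=C\CCC(=O)O1 | intermediate
23 | (8R,5Z)-8-{(1R,2R)-2-[(1R,2S,3Z,6Z,9Z)-1-hydroxy-2-(trimethylsilyl)dodeca-3,6,9-trien-1-yl]cyclopropyl}-3,4,7,8-tetrahydro-2H-oxocin-2-one | CC/C=C\C/C=C\C/C=C\[C@H]([Si](C)(C)C)[C@H](O)[C@@H]1C[C@H]1[C@H]1C/C=C\CCC(=O)O1 | intermediate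
24 | (13S,14S)-cis-13,14-epoxide of 23, oxygen anti to silicon (not isolated) | CC/C=C\C/C=C\C[C@@H]1O[C@@H]1[C@H]([Si](C)(C)C)[C@H](O)[C@@H]1C[C@H]1[C@H]1C/C=C\CCC(=O)O1 | intermediate
25 | (8R,5Z)-8-{(1R,2R)-2-[(1S,2E,4S,6Z,9Z)-1,4-dihydroxydodeca-2,6,9-trien-1-yl]cyclopropyl}-3,4,7,8-tetrahydro-2H-oxocin-2-one (CNP0319393.2) | CC/C=C\C/C=C\C[C@H](O)/C=C/[C@H](O)[C@@H]1C[C@H]1[C@H]1C/C=C\CCC(=O)O1 | target

The name of 23 in the compound list is the valid one; the Product line of step 8 refers to the same compound.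

**Step count and risks**
Total: 9 steps. Longest linear sequence: 7 steps (1, 2, 3, 4, 5, 8, 9). Steps 6 and 7 are one-step side branches.

Step 8 is the most likely to fail. s-BuLi may attack the bis-allylic C18–H or the allylic C15–H of 15 instead of the carbamate-directed C14–H. The fallback makes the same carbanion by tin–lithium exchange on a preformed stereocentre. It sets out from 13 and comes back at 19.
- Dess–Martin oxidation of 13 gives (3Z,6Z)-nona-3,6-dienal F1.
- Bu3SnLi (THF, −78 °C) adds to give lithium 1-(tributylstannyl)nona-3,6-dien-1-olate F2.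
- F2 is oxidised in the same flask with 1,1′-(azodicarbonyl)dipiperidine to the acylstannane (3Z,6Z)-1-(tributylstannyl)nona-3,6-dien-1-one F3.
- LiAlH(OEt)(1,1′-bi-2-naphtholate) (BINAL-H, the enantiomer that gives the R carbinol) reduces F3 to (1R,3Z,6Z)-1-(tributylstannyl)nona-3,6-dien-1-ol F4.
- 14 with Et3N gives (1R,3Z,6Z)-1-(tributylstannyl)nona-3,6-dien-1-yl N,N-diisopropylcarbamate F5.
- n-BuLi (Et2O, −78 °C, minutes) exchanges tin for lithium with retention to give 19, which continues as in step 8.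

Step 9 is the second risk. If 24 opens before the oxidant is quenched, the freed allylic diol can be over-epoxidised, and selectivity among four Z alkenes may be incomplete. The fallback replaces alkene oxidation with C–B oxidation. It sets out from 12 and 19 and comes back at 25.
- HC≡CMgBr (THF, −78 °C) adds to the aldehyde of 12. After separation of the C11 epimers this gives the propargylic alcohol (11R descriptor, same spatial sense as 11S in 25) F6.
- TBSCl/imidazole gives its silyl ether F7.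
- Pinacolborane with Cp2Zr(H)Cl (10 mol%) gives the (12E)-alkenylboronate F8.
- 19 adds to the boron of F8 at −78 °C to give the boronate complex F9.
- With MgBr2·OEt2 and warming, the alkenyl group of F9 shifts to C14 with inversion to give the (14S)-allylic boronate F10.
- NaBO3·4H2O oxidises only the C–B bond, with retention, to give the 11-O-TBS ether of the target F11.
- HF·pyridine frees 25.

Step 4 is the third risk, because eight-membered lactone formation by metathesis can lose out to oligomerisation. The fallback builds the Z alkene first and closes the C–O bond last. It sets out from 8 and comes back at 10.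
- 8 is quenched with water instead of 6 to give (1R,2R)-2-[(1R)-1-hydroxybut-3-en-1-yl]-N,N-dimethylcyclopropane-1-carboxamide F12.
- Ozonolysis (O3, CH2Cl2, −78 °C; Me2S) gives (1R,2R)-2-[(1R)-1-hydroxy-3-oxopropyl]-N,N-dimethylcyclopropane-1-carboxamide F13.
- A Z-selective Wittig reaction with the ylide from (3-carboxypropyl)triphenylphosphonium bromide and excess NaN(SiMe3)2 gives (4Z,7R)-7-[(1R,2R)-2-(dimethylcarbamoyl)cyclopropyl]-7-hydroxyhept-4-enoic acid F14.
- Yamaguchi lactonisation (2,4,6-trichlorobenzoyl chloride, Et3N; DMAP, toluene, high dilution) closes the ring to 10.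

**Further compounds**
F1 | step 8 | (3Z,6Z)-nona-3,6-dienal | CC/C=C\C/C=C\CC=O
F2 | step 8 | lithium (3Z,6Z)-1-(tributylstannyl)nona-3,6-dien-1-olate (racemic) | CC/C=C\C/C=C\CC(O[Li])[Sn](CCCC)(CCCC)CCCC
F3 | step 8 | (3Z,6Z)-1-(tributylstannyl)nona-3,6-dien-1-one | CC/C=C\C/C=C\CC(=O)[Sn](CCCC)(CCCC)CCCC
F4 | step 8 | (1R,3Z,6Z)-1-(tributylstannyl)nona-3,6-dien-1-ol | CC/C=C\C/C=C\C[C@H](O)[Sn](CCCC)(CCCC)CCCC
F5 | step 8 | (1R,3Z,6Z)-1-(tributylstannyl)nona-3,6-dien-1-yl N,N-diisopropylcarbamate | CC/C=C\C/C=C\C[C@@H]([Sn](CCCC)(CCCC)CCCC)OC(=O)N(C(C)C)C(C)C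
F6 | step 9 | (8R,5Z)-8-{(1R,2R)-2-[(1R)-1-hydroxyprop-2-yn-1-yl]cyclopropyl}-3,4,7,8-tetrahydro-2H-oxocin-2-one | C#C[C@H](O)[C@@H]1C[C@H]1[C@H]1C/C=C\CCC(=O)O1
F7 | step 9 | tert-butyldimethylsilyl ether of F6 | C#C[C@H](O[Si](C)(C)C(C)(C)C)[C@@H]1C[C@H]1[C@H]1C/C=C\CCC(=O)O1
F8 | step 9 | (12E,11S)-11-(tert-butyldimethylsilyloxy)-13-(pinacolatoboryl) C1–C13 alkenylboronate | CC1(C)OB(/C=C/[C@H](O[Si](C)(C)C(C)(C)C)[C@@H]2C[C@H]2[C@H]2C/C=C\CCC(=O)O2)OC1(C)C
F9 | step 9 | lithium boronate complex from 19 and F8 | CC/C=C\C/C=C\C[C@@H]([B-]1(/C=C/[C@H](O[Si](C)(C)C(C)(C)C)[C@@H]2C[C@H]2[C@H]2C/C=C\CCC(=O)O2)OC(C)(C)C(C)(C)O1)OC(=O)N(C(C)C)C(C)C.[Li+]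
F10 | step 9 | (14S)-14-(pinacolatoboryl)-11-O-TBS allylic boronate | CC/C=C\C/C=C\C[C@H](B1OC(C)(C)C(C)(C)O1)/C=C/[C@H](O[Si](C)(C)C(C)(C)C)[C@@H]1C[C@H]1[C@H]1C/C=C\CCC(=O)O1
F11 | step 9 | 11-O-(tert-butyldimethylsilyl) ether of 25 | CC/C=C\C/C=C\C[C@H](O)/C=C/[C@H](O[Si](C)(C)C(C)(C)C)[C@@H]1C[C@H]1[C@H]1C/C=C\CCC(=O)O1
F12 | step 4 | (1R,2R)-2-[(1R)-1-hydroxybut-3-en-1-yl]-N,N-dimethylcyclopropane-1-carboxamide | CN(C)C(=O)[C@@H]1C[C@H]1[C@H](O)CC=C
F13 | step 4 | (1R,2R)-2-[(1R)-1-hydroxy-3-oxopropyl]-N,N-dimethylcyclopropane-1-carboxamide | CN(C)C(=O)[C@@H]1C[C@H]1[C@H](O)CC=O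
F14 | step 4 | (4Z,7R)-7-[(1R,2R)-2-(dimethylcarbamoyl)cyclopropyl]-7-hydroxyhept-4-enoic acid | CN(C)C(=O)[C@@H]1C[C@H]1[C@H](O)C/C=C\CCC(=O)O
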